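## The problem

The target **27** is (13R)-2β-acetoxylabd-8(17)-en-15-oic acid, (2R,5S,9S,10S,13R). Labdane numbering is used throughout: ring A = C1–C5 and C10, ring B = C5–C10, C17 = the methylene carbon on C8, C18/C19 = the methyls on C4, C20 = the methyl on C10, C11–C15 = the chain on C9, C16 = the methyl on C13. The two rings are trans-fused through C5 (H) and the quaternary C10, so the core task is to join a tertiary and a quaternary centre between the gem-dimethyl carbon C4 and C9. Once C5 and C10 are fixed, the axial methyls C19 and C20 cover the β face. C9 then follows by hydrogen delivery to the α face, and its equatorial chain is also the thermodynamic arrangement next to a C8 carbonyl. The C2 oxygen is axial and syn to both axial methyls, so it cannot be placed by SN2 displacement or by equatorial-selective methods. It must come from α-face attack followed by anti opening, or from hydride delivery to a C2 ketone. C13 is too far from the ring to be controlled by it and has to be brought in as a finished stereocentre. The exocyclic 8(17)-alkene isomerises in acid and reacts with electrophiles, boranes and hydrogen, and the acetate must end beside a free acid, so the methylene and the acetate belong at the end. The enabling feature is that C5 (H, bonded to C4 and C6) and C10 (methyl, bonded to C9) are adjacent with C6 and C9 trans. This is the pattern left by adding a carbon nucleophile to the β-carbon and a carbon electrophile to the α-carbon of 2,4,4-trimethylcyclohex-2-enone **1**, whose ring carbons are C1–C5 and C10. The cost is that the carbonyl of **1** sits at C1, whereas the target is oxygenated at C2.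

## Retrosynthesis

**Acetate, acid and methylene last.** The C2–O acyl bond, the methyl ester and the C8=C17 bond are cut first: **27** comes from hydroxy acid **25**, **25** from ester **24**, and **24** from the C8 ketone **23** by methylenation. Acetylating the hydroxy acid last avoids a selective ester hydrolysis beside an acetate. Making the alkene from a ketone keeps it out of every electrophilic, radical and reductive step. The forward steps only need a hindered axial alcohol to be acylated and an α-branched ketone to be methylenated.

**C2–O from the C1=C2 alkene.** The 2β-hydroxyl of **23** is traced through **22** and bromohydrin **21** to trienone **20**: the C2–O and C1–H bonds are cut, and the C6–C7 and C9–C11 hydrogens are removed. A bromohydrin is preferred to hydroboration because in **20** the C1=C2 bond is the only electron-rich alkene and the ketone can stay unprotected. It is preferred to oxidation–reduction at C2 because anti opening at C2 gives the axial 2β-alcohol directly. Hydrogenation of the two enone double bonds then sets C9 from the α face. The forward reaction must deliver bromine to the α face and water to C2 from the β face.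

**C9–C11 by aldol condensation.** Cutting the C9=C11 bond of **20** gives dienone **12** and aldehyde **16** by way of aldol **18**. The enone in **12** makes C9 the only kinetically accessible α-position, which a saturated C8 ketone would not guarantee. Condensation is chosen over alkylation because an aldehyde reacts at the neopentyl C9 where an alkyl halide would be slow. Aldehyde **16** carries C13 and comes in three steps from 3-methylglutaric anhydride **13** through hemiester **14** and hydroxy ester **15**. The stereocentre is created by desymmetrisation of a prochiral anhydride.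

**Ring B by ozonolysis and aldol; C1 kept as an enol triflate.** Dienone **12** comes from enone triflate **11** by reduction of the C–O bond. Cutting C6=C7 of **11** gives keto aldehyde **9**, whose two carbonyls are the vinyl and methallyl groups of triene triflate **7**. The alternative of reducing the C1 ketone, silylating, and later deprotecting, oxidising and eliminating would cost four more steps and end in a neopentyl dehydration that invites skeletal shifts. The triflate masks the C1 carbonyl (nothing at C1 can enolise during the aldol), is electron-poor enough to survive ozone, and becomes the C1=C2 alkene in one step. The forward demands are chemoselective ozonolysis and a six-membered aldol closure.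

**C5–C6 and C9–C10 in one flask.** Triflate **7** is made from ketone **5**. Cutting the vinyl group from C5 and the methallyl group from C10 of **5** leads to enone **1**, vinylmagnesium bromide **2** and 3-bromo-2-methylpropene **3**. No other cut sets both ring-fusion centres, including the quaternary one, from three purchasable components with reagent-controlled absolute configuration. The forward step must transfer vinyl enantioselectively to a β-carbon next to a quaternary carbon, and must alkylate the resulting tetrasubstituted enolate anti to the vinyl group.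

## Roads not taken

**Alternative 1:** Both rings are opened at C5–C10 and C8–C9, which turns trans-octalin **A2** into the acyclic (2E,8E,10E)-trienoate **A1**. In the forward direction, heat or Me2AlCl lets the C9=C10 enoate of **A1** add across its C5=C6–C7=C8 silyloxydiene.
- Merits: one step closes rings A and B and sets C5, C8, C9 and C10. C9 already carries C11 at the ester level, and the ring A oxygen is present from the start, so no carbonyl has to be moved.
- Weak points: **A1** needs a long linear synthesis with three defined alkenes and a silyl dienol ether. Decatrienes of this tether length usually give trans/cis mixtures, and here a trisubstituted dienophile must form the quaternary C10 next to C5 and the gem-dimethyl carbon. The only resident stereocentre, C2, is remote and ends equatorial (2α) in **A2**, so it must later be inverted by oxidation and reduction. C6=C7, the C8 oxygen and a four-carbon homologation with C13 remain to be dealt with.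
- Comparison: this road is stronger in complexity gained per step and avoids the C1 problem. The chosen plan offers in return catalyst-set absolute configuration in the first step from bought materials, and a rigid decalin that controls C9 and C2 afterwards.

**Alternative 2:** The C10–C20 bond is cut, so the angular methyl is delivered last from the C2 oxygen. Bu3SnH and AIBN convert the (bromomethyl)dimethylsilyl ether **A3** of a 5(10)-octalin-2β-ol into an α-silyl radical. It adds 6-exo-trig to C10, the C5 radical takes hydrogen on the α face, and cyclic siloxane **A4** results. Cleavage of C–Si then leaves the methyl and the free 2β-alcohol.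
- Merits: the cis relation between the axial C2 oxygen and C20 is enforced by the tether. That is exactly the point where the chosen plan depends on a hindered anti opening (step 11).
- Weak points: the radical must attack a tetrasubstituted alkene to make the quaternary centre, in competition with simple reduction and 7-endo attack. The trans fusion depends on axial hydrogen transfer to a tertiary radical beside the gem-dimethyl group. Turning C–Si into C–H rather than C–OH needs forcing conditions. The whole octalin **A3**, with C9 and C13 in place and no angular methyl to guide C9, must be built first.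
- Comparison: this road is better for C2, but it puts the quaternary centre and the ring fusion at the very end. The chosen plan settles both in step 1.

**Alternative 3:** C5–C10 is cut inside ring A. The silyl ketene acetal of the 6-alkenyl δ-lactone **A5** (LiN(i-Pr)2, Me3SiCl, then heat) rearranges through a boat in an Ireland–Claisen ring contraction to cyclohexene acid **A6**.
- Merits: C5 and C10 arise by chirality transfer from one carbinol centre. Ring A arrives with the C1=C2 alkene, the handle the chosen plan needs two steps to make from the C1 ketone, and C6 arrives at the acid level.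
- Weak points: the lactone ring forces a boat-like, bicyclo[2.2.2]-type transition state. To place C20 cis to C6 the alkene of **A5** must be Z, which pushes the larger C9 arm against the gem-dimethyl carbon while a tertiary and a quaternary centre are joined. **A5** needs an enantiopure carbinol and a Z-trisubstituted alkene, a stoichiometric stereocentre that is then destroyed. Ring B must still be built from the acid and the masked ketone.
- Comparison: this road handles the C1/C2 problem more directly. The chosen plan reaches the same two centres catalytically in one step from commercial materials and closes ring B by a simple aldol.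

Key step: step 1

Remarks on the chemistry (assumptions):
- The target SMILES is read as the normal labdane (5S,9S,10S) with an axial 2β-acetoxy group (2R) and 13R. Labdane-type names of **18**–**27** imply 5α-H, 10β-methyl and, where C9 is sp3, 9α-H.
- L* = O,O'-(1,1'-binaphthalene-2,2'-diyl) N,N-bis(1-phenylethyl)phosphoramidite. The antipode that gives the 3S adduct is chosen by a test reaction on **1**; both antipodes are available.
- **8**, **10**, **18** and **19** are epimer mixtures at centres that are erased in the same or the next step. **20**–**22** are drawn as the expected 9(11)Z isomers; the geometry is erased in step 13.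

## Route

Step 1
Reactants: 1 2,4,4-trimethylcyclohex-2-en-1-one; 2 vinylmagnesium bromide; 3 3-bromo-2-methylpropene
Product: 5 (2R,3S)-2,4,4-trimethyl-2-(2-methylprop-2-en-1-yl)-3-vinylcyclohexan-1-one, via bromomagnesium enolate 4 (not isolated)
Conditions: Cu(OTf)2 (5 mol%), L* (10 mol%), CH2Cl2/t-BuOMe, −78 to −40 °C, slow addition of 2 (1.3 equiv); then 3 (3 equiv), DMPU, −40 °C to rt
Reagents that add atoms: none
Why: The Grignard reagent reduces Cu(OTf)2 to a monovalent copper–phosphoramidite complex, which takes up a vinyl group, binds the enone and transfers vinyl to the β-carbon C5 by oxidative addition and reductive elimination, leaving the regiodefined bromomagnesium enolate 4. The enolate is then C-alkylated at C10 by the allylic bromide in an SN2 reaction, so C5–C6 and C9–C10 form in one flask and no ring is closed. The closest known reaction type is the copper-catalysed asymmetric conjugate addition of Grignard reagents to cyclohexenones (4,4-dimethyl- and 2-methylcyclohexenone included) with trapping of the magnesium enolate by allylic halides. C5 is set by the chiral ligand, which selects the enone face. C10 is set by the substrate: the vinyl group next to the enolate carbon sits pseudoaxial to avoid allylic strain with the enolate methyl, and the electrophile enters anti to it, leaving the methyl cis to the vinyl group as a trans-decalin requires. The step needs 1,4- over 1,2-addition (copper catalysis and slow addition), enantioselectivity (ligand), C- over O-alkylation (soft allylic bromide with DMPU) and anti diastereoselectivity. Regiochemistry is not in question, because the enolate is formed only at C10 and alkylation is faster than proton transfer to the C2 side.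

Step 2
Reactants: 5 (2R,3S)-2,4,4-trimethyl-2-(2-methylprop-2-en-1-yl)-3-vinylcyclohexan-1-one
Product: 7 (5S,6R)-5-ethenyl-4,4,6-trimethyl-6-(2-methylprop-2-en-1-yl)cyclohex-1-en-1-yl trifluoromethanesulfonate, via potassium enolate 6 (not isolated)
Conditions: KN(SiMe3)2, THF, −78 °C; PhNTf2, −78 to 0 °C
Reagents that add atoms: N-phenylbis(trifluoromethanesulfonimide), O=S(=O)(N(c1ccccc1)S(=O)(=O)C(F)(F)F)C(F)(F)F
Why: C2 is the only enolisable position of 5 (C10 is quaternary), so O-sulfonylation of the enolate gives a single enol triflate, a standard reaction of hindered α-quaternary ketones; the triflate masks the C1 carbonyl through steps 3 and 4 and is the precursor of the C1=C2 alkene.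

Step 3
Reactants: 7 (5S,6R)-5-ethenyl-4,4,6-trimethyl-6-(2-methylprop-2-en-1-yl)cyclohex-1-en-1-yl trifluoromethanesulfonate
Product: 9 (5S,6R)-5-formyl-4,4,6-trimethyl-6-(2-oxopropyl)cyclohex-1-en-1-yl trifluoromethanesulfonate, via bis-ozonide 8 (not isolated)
Conditions: O3, CH2Cl2, −78 °C, Sudan Red 7B as end-point indicator; then PPh3, −78 °C to rt
Reagents that add atoms: ozone, [O-][O+]=O
Why: Ozonolysis with reductive work-up turns the vinyl group into the C6 aldehyde and the methallyl group into the C8 methyl ketone; both are electron-rich alkenes and should react far faster than the electron-poor, sulfonyloxy-substituted double bond, with the dye marking the end point, and C5 and C10 are not touched.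

Step 4
Reactants: 9 (5S,6R)-5-formyl-4,4,6-trimethyl-6-(2-oxopropyl)cyclohex-1-en-1-yl trifluoromethanesulfonate
Product: 11 (4aS,8aR)-4,4,8a-trimethyl-7-oxo-3,4,4a,7,8,8a-hexahydronaphthalen-1-yl trifluoromethanesulfonate, via aldol 10 (not isolated)
Conditions: p-TsOH·H2O (10 mol%), benzene, reflux, Dean–Stark trap
Reagents that add atoms: none
Why: Acid-catalysed intramolecular aldol condensation: the methyl-ketone enol (C7) adds to the C6 aldehyde in a 6-(enolendo)-exo-trig closure of ring B and water is lost to give the conjugated enone; the other enol (C9) could only close a four-membered ring, no C1 ketone is present to compete, the vinyl triflate tolerates acid, and the trans fusion follows from the trans C5/C10 relationship of step 1.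

Step 5
Reactants: 11 (4aS,8aR)-4,4,8a-trimethyl-7-oxo-3,4,4a,7,8,8a-hexahydronaphthalen-1-yl trifluoromethanesulfonate
Product: 12 (4aS,8aS)-5,5,8a-trimethyl-4a,5,6,8a-tetrahydronaphthalen-2(1H)-one
Conditions: Pd(OAc)2 (5 mol%), PPh3 (10 mol%), HCO2H, Bu3N, DMF, 60 °C
Reagents that add atoms: none
Why: Palladium-catalysed formate reduction of an enol triflate (oxidative addition to zerovalent palladium, formate exchange, loss of CO2, C–H reductive elimination) is routine for enol triflates next to a quaternary carbon and leaves the enone alone; it gives the C1=C2 alkene regiospecifically.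

Step 6
Reactants: 13 3-methylglutaric anhydride
Product: 14 (3R)-5-methoxy-3-methyl-5-oxopentanoic acid
Conditions: MeOH (10 equiv), (DHQD)2AQN or (DHQ)2AQN (bis-dihydroquinidine or bis-dihydroquinine anthraquinone-1,4-diyl diether, 10 mol%), Et2O, −40 °C
Reagents that add atoms: methanol, CO
Why: Alkaloid-catalysed desymmetrising alcoholysis of a prochiral cyclic anhydride differentiates the two enantiotopic carbonyl groups and so sets C13; the pseudoenantiomeric catalyst that gives the R hemiester is used, and the enantiomeric purity can be raised by crystallising an amine salt of 14.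

Step 7
Reactants: 14 (3R)-5-methoxy-3-methyl-5-oxopentanoic acid
Product: 15 methyl (3R)-5-hydroxy-3-methylpentanoate
Conditions: BH3·SMe2 (1.1 equiv), THF, −10 °C to rt; neutral aqueous work-up
Reagents that add atoms: none
Why: Borane reduces a carboxylic acid through its acyloxyborane much faster than a methyl ester; neutral work-up and immediate use avoid lactonisation of the δ-hydroxy ester, and the stereocentre is not involved.

Step 8
Reactants: 15 methyl (3R)-5-hydroxy-3-methylpentanoate
Product: 16 methyl (3R)-3-methyl-5-oxopentanoate
Conditions: Dess–Martin periodinane, NaHCO3, CH2Cl2, 0 °C to rt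
Reagents that add atoms: none
Why: Buffered periodinane oxidation of a primary alcohol stops at the aldehyde; the stereocentre is β to the new carbonyl and cannot epimerise.

Step 9
Reactants: 12 (4aS,8aS)-5,5,8a-trimethyl-4a,5,6,8a-tetrahydronaphthalen-2(1H)-one; 16 methyl (3R)-3-methyl-5-oxopentanoate
Product: 18 methyl (13R)-11-hydroxy-8-oxo-17-norlabda-1,6-dien-15-oate, via lithium dienolate 17 (not isolated)
Conditions: LiN(i-Pr)2 (1.1 equiv), THF, −78 °C; then 16 (1.3 equiv), −78 °C; AcOH quench at −78 °C
Reagents that add atoms: none
Why: Kinetic deprotonation of an enone by a lithium amide takes the α′ hydrogen (C9), not the γ hydrogen (C5), and the cross-conjugated dienolate adds to the aldehyde to form C9–C11, as in α′-aldol reactions of enones with a neopentyl α′ carbon; C1 is an sp2 CH at this stage, so the position peri to C9 is unencumbered, and the uncontrolled centres at C9 and C11 are removed in step 10.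

Step 10
Reactants: 18 methyl (13R)-11-hydroxy-8-oxo-17-norlabda-1,6-dien-15-oate
Product: 20 methyl (9(11)Z,13R)-8-oxo-17-norlabda-1,6,9(11)-trien-15-oate, via mesylate 19 (not isolated)
Conditions: MsCl, Et3N, CH2Cl2, 0 °C; then DBU, rt
Reagents that add atoms: none
Why: Mesylation followed by E1cB elimination gives the conjugated 9(11)-alkylidene ketone; the Z isomer, with the chain on the carbonyl side and away from the quaternary C10, is expected, and either geometry serves.

Step 11
Reactants: 20 methyl (9(11)Z,13R)-8-oxo-17-norlabda-1,6,9(11)-trien-15-oate
Product: 21 methyl (9(11)Z,13R)-1α-bromo-2β-hydroxy-8-oxo-17-norlabda-6,9(11)-dien-15-oate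
Conditions: NBS (1.1 equiv), acetone/H2O (4:1), 0 °C, dark
Reagents that add atoms: N-bromosuccinimide, O=C1CCC(=O)N1Br; water, O
Why: Bromohydrin formation: only the C1=C2 alkene is electron-rich, since the other two are conjugated to the ketone; bromine adds to the α face away from the axial C19 and C20 methyls, and water opens the bromonium ion anti at C2 in the trans-diaxial (Fürst–Plattner) sense, C1 being neopentyl, as in halohydrin formation from 4,4-dimethyl 2-ene triterpenoids, which sets C2 as the axial 2β-alcohol.

Step 12
Reactants: 21 methyl (9(11)Z,13R)-1α-bromo-2β-hydroxy-8-oxo-17-norlabda-6,9(11)-dien-15-oate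
Product: 22 methyl (9(11)Z,13R)-2β-hydroxy-8-oxo-17-norlabda-6,9(11)-dien-15-oate
Conditions: Bu3SnH (1.5 equiv), AIBN (10 mol%), toluene (0.2 M), 80 °C
Reagents that add atoms: none
Why: Radical chain dehalogenation; bromine abstraction is much faster than stannyl addition to the enones, the secondary C1 radical is reduced at this tin hydride concentration before it can rearrange, and C2 is unaffected.

Step 13
Reactants: 22 methyl (9(11)Z,13R)-2β-hydroxy-8-oxo-17-norlabda-6,9(11)-dien-15-oate
Product: 23 methyl (13R)-2β-hydroxy-8-oxo-17-norlabdan-15-oate
Conditions: H2 (1 atm), Pd/C (10 wt% palladium on carbon), EtOAc, rt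
Reagents that add atoms: none
Why: Heterogeneous hydrogenation saturates both enone double bonds and leaves the ketone and ester; hydrogen reaches C9 from the α face because the axial C20 methyl covers the β face, giving 9α-H with an equatorial chain, which is also the thermodynamic configuration next to the C8 ketone (any 9-epimer would be converged by NaOMe in MeOH).

Step 14
Reactants: 23 methyl (13R)-2β-hydroxy-8-oxo-17-norlabdan-15-oate
Product: 24 methyl (13R)-2β-hydroxylabd-8(17)-en-15-oate
Conditions: Ph3PCH3Br (4 equiv), KOt-Bu (3.8 equiv), toluene, rt to 60 °C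
Reagents that add atoms: methyltriphenylphosphonium bromide, C[P+](c1ccccc1)(c1ccccc1)c1ccccc1.[Br-]
Why: Wittig methylenation of the C8 ketone is the standard entry to labd-8(17)-enes; one equivalent of base is taken by the hydroxyl, the ester is inert to the non-stabilised ylide, and C9 already holds its stable configuration.

Step 15
Reactants: 24 methyl (13R)-2β-hydroxylabd-8(17)-en-15-oate
Product: 25 (13R)-2β-hydroxylabd-8(17)-en-15-oic acid
Conditions: LiOH·H2O, THF/MeOH/H2O, rt to 40 °C; then dilute HCl to pH 3 at 0 °C
Reagents that add atoms: lithium hydroxide, [Li+].[OH-]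
Why: Saponification of an unhindered methyl ester; the exocyclic alkene is stable to base and to brief cold acidification, and no stereocentre is at risk.

Step 16
Reactants: 25 (13R)-2β-hydroxylabd-8(17)-en-15-oic acid
Product: 27 (13R)-2β-acetoxylabd-8(17)-en-15-oic acid, via mixed anhydride 26 (not isolated)
Conditions: Ac2O (5 equiv), DMAP (0.3 equiv), pyridine, rt to 50 °C; then H2O, THF, rt
Reagents that add atoms: acetic anhydride, CC(=O)OC(C)=O
Why: DMAP-catalysed acylation of the hindered axial 2β-alcohol proceeds with retention because the C2–O bond is not broken; the carboxyl group is carried through as the mixed anhydride, which the aqueous stir hydrolyses back to the acid, so 27 is reached without a selective ester cleavage.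

## Compound list

1 | 2,4,4-trimethylcyclohex-2-en-1-one | CC1=CC(C)(C)CCC1=O | starting material
2 | vinylmagnesium bromide | C=C[Mg]Br | starting material
3 | 3-bromo-2-methylpropene | C=C(C)CBr | starting material
4 | bromomagnesium (3S)-3-ethenyl-2,4,4-trimethylcyclohex-1-en-1-olate | C=C[C@@H]1C(C)=C(O[Mg]Br)CCC1(C)C | intermediate
5 | (2R,3S)-2,4,4-trimethyl-2-(2-methylprop-2-en-1-yl)-3-vinylcyclohexan-1-one | O=C1CCC(C)(C)[C@H](C=C)[C@@]1(C)CC(C)=C | intermediate
6 | potassium (5S,6R)-5-ethenyl-4,4,6-trimethyl-6-(2-methylprop-2-en-1-yl)cyclohex-1-en-1-olate | [K+].[O-]C1=CCC(C)(C)[C@H](C=C)[C@@]1(C)CC(C)=C | intermediate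
7 | (5S,6R)-5-ethenyl-4,4,6-trimethyl-6-(2-methylprop-2-en-1-yl)cyclohex-1-en-1-yl trifluoromethanesulfonate | FC(F)(F)S(=O)(=O)OC1=CCC(C)(C)[C@H](C=C)[C@@]1(C)CC(C)=C | intermediate
8 | (5S,6R)-4,4,6-trimethyl-6-[(3-methyl-1,2,4-trioxolan-3-yl)methyl]-5-(1,2,4-trioxolan-3-yl)cyclohex-1-en-1-yl trifluoromethanesulfonate (bis-ozonide, epimers at the trioxolane carbons) | FC(F)(F)S(=O)(=O)OC1=CCC(C)(C)[C@H](C2OOCO2)[C@@]1(C)CC3(C)OOCO3 | intermediate
9 | (5S,6R)-5-formyl-4,4,6-trimethyl-6-(2-oxopropyl)cyclohex-1-en-1-yl trifluoromethanesulfonate | FC(F)(F)S(=O)(=O)OC1=CCC(C)(C)[C@H](C=O)[C@@]1(C)CC(C)=O | intermediate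
10 | (4aS,8aR)-5-hydroxy-4,4,8a-trimethyl-7-oxo-3,4,4a,5,6,7,8,8a-octahydronaphthalen-1-yl trifluoromethanesulfonate (carbinol epimers) | O=C1CC(O)[C@H]2C(C)(C)CC=C(OS(=O)(=O)C(F)(F)F)[C@]2(C)C1 | intermediate
11 | (4aS,8aR)-4,4,8a-trimethyl-7-oxo-3,4,4a,7,8,8a-hexahydronaphthalen-1-yl trifluoromethanesulfonate | O=C1C=C[C@H]2C(C)(C)CC=C(OS(=O)(=O)C(F)(F)F)[C@]2(C)C1 | intermediate
12 | (4aS,8aS)-5,5,8a-trimethyl-4a,5,6,8a-tetrahydronaphthalen-2(1H)-one | O=C1C=C[C@H]2C(C)(C)CC=C[C@]2(C)C1 | intermediate
13 | 3-methylglutaric anhydride | CC1CC(=O)OC(=O)C1 | starting material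
14 | (3R)-5-methoxy-3-methyl-5-oxopentanoic acid | OC(=O)C[C@@H](C)CC(=O)OC | intermediate
15 | methyl (3R)-5-hydroxy-3-methylpentanoate | OCC[C@@H](C)CC(=O)OC | intermediate
16 | methyl (3R)-3-methyl-5-oxopentanoate | O=CC[C@@H](C)CC(=O)OC | intermediate
17 | lithium 5,5,8a-trimethyl-4a,5,6,8a-tetrahydronaphthalen-2-olate (C8=C9/C6=C7 dienolate of 12; C5 and C10 as in 12) | [Li+].[O-]C1C=C[C@H]2C(C)(C)CC=C[C@]2(C)C=1 | intermediate
18 | methyl (13R)-11-hydroxy-8-oxo-17-norlabda-1,6-dien-15-oate (epimers at C9 and C11) | O=C1C=C[C@H]2C(C)(C)CC=C[C@]2(C)C1C(O)C[C@@H](C)CC(=O)OC | intermediate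
19 | methyl (13R)-11-(methanesulfonyloxy)-8-oxo-17-norlabda-1,6-dien-15-oate (epimers at C9 and C11) | O=C1C=C[C@H]2C(C)(C)CC=C[C@]2(C)C1C(OS(C)(=O)=O)C[C@@H](C)CC(=O)OC | intermediate
20 | methyl (9(11)Z,13R)-8-oxo-17-norlabda-1,6,9(11)-trien-15-oate | O=C1C=C[C@H]2C(C)(C)CC=C[C@]2(C)/C1=C/C[C@@H](C)CC(=O)OC | intermediate
21 | methyl (9(11)Z,13R)-1α-bromo-2β-hydroxy-8-oxo-17-norlabda-6,9(11)-dien-15-oate | O=C1C=C[C@H]2C(C)(C)C[C@@H](O)[C@H](Br)[C@]2(C)/C1=C/C[C@@H](C)CC(=O)OC | intermediate
22 | methyl (9(11)Z,13R)-2β-hydroxy-8-oxo-17-norlabda-6,9(11)-dien-15-oate | O=C1C=C[C@H]2C(C)(C)C[C@@H](O)C[C@]2(C)/C1=C/C[C@@H](C)CC(=O)OC | intermediate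
23 | methyl (13R)-2β-hydroxy-8-oxo-17-norlabdan-15-oate | O=C1CC[C@H]2C(C)(C)C[C@@H](O)C[C@]2(C)[C@H]1CC[C@@H](C)CC(=O)OC | intermediate
24 | methyl (13R)-2β-hydroxylabd-8(17)-en-15-oate | C=C1CC[C@H]2C(C)(C)C[C@@H](O)C[C@]2(C)[C@H]1CC[C@@H](C)CC(=O)OC | intermediate
25 | (13R)-2β-hydroxylabd-8(17)-en-15-oic acid | C=C1CC[C@H]2C(C)(C)C[C@@H](O)C[C@]2(C)[C@H]1CC[C@@H](C)CC(=O)O | intermediate
26 | acetic (13R)-2β-acetoxylabd-8(17)-en-15-oic anhydride | C=C1CC[C@H]2C(C)(C)C[C@@H](OC(C)=O)C[C@]2(C)[C@H]1CC[C@@H](C)CC(=O)OC(C)=O | intermediate
27 | (13R)-2β-acetoxylabd-8(17)-en-15-oic acid, (2R,5S,9S,10S,13R) | C=C1CC[C@H]2C(C)(C)C[C@@H](OC(C)=O)C[C@]2(C)[C@H]1CC[C@@H](C)CC(=O)O | target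

## Step count and least certain steps

Total: 16 steps. Longest linear sequence: 13 steps (steps 1–5 and 9–16). The aldehyde **16** takes 3 steps (6–8) and joins at step 9.

**Step 1 (key step).** Vinyl transfer to a β-carbon flanked by the gem-dimethyl carbon and an α-methyl group may be slow. An uncatalysed background addition would then erode enantioselectivity or give 1,2-addition. The hindered tetrasubstituted magnesium enolate may also alkylate sluggishly, with proton transfer, O-alkylation, or loss of anti selectivity because the axial C4 methyl sits on the anti face. The fallback separates the two bond formations and changes both the metal and the enolate. It sets out from **1**: rhodium-catalysed asymmetric conjugate addition of K[CH2=CHBF3] ([RhCl(C8H12)]2 with the appropriate antipode of 2,2'-bis(diphenylphosphino)-1,1'-binaphthyl, dioxane/H2O, heat) should give (3R)-3-ethenyl-2,4,4-trimethylcyclohexan-1-one F1 (same C5 configuration as **5**; mixture at the α-carbon). Thermodynamic silylation (Me3SiCl, NaI, Et3N, MeCN) should give the tetrasubstituted enol ether [(3S)-3-ethenyl-2,4,4-trimethylcyclohex-1-en-1-yl]oxy(trimethyl)silane F2. MeLi in THF then releases the lithium enolate, which is alkylated with **3** in the presence of HMPA. The route is rejoined at **5**.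

**Step 3.** The vinyl group lies between two quaternary carbons and may react slowly, so ozone may begin to attack the enol triflate double bond before both terminal alkenes are consumed. That would mean over-oxidation and loss of the C1 handle. The fallback replaces ozone by osmylation, which discriminates more strongly against electron-poor alkenes. It sets out from **7**: OsO4 (2 mol%) with N-methylmorpholine N-oxide in acetone/H2O should give (5S,6R)-5-(1,2-dihydroxyethyl)-6-(2,3-dihydroxy-2-methylpropyl)-4,4,6-trimethylcyclohex-1-en-1-yl trifluoromethanesulfonate F3. NaIO4 in THF/H2O then cleaves both diols, and the route is rejoined at **9**.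

**Step 9.** The lithium dienolate is neopentyl at C9 and the aldehyde is enolisable. Proton transfer from the aldehyde may therefore outrun addition and return **12**, and the adduct may revert on warming. The fallback uses a Lewis-acid-mediated Mukaiyama aldol in place of the basic enolate. It sets out from **12**: LiN(i-Pr)2 then Me3SiCl (THF, −78 °C) should give trimethyl[(5,5,8a-trimethyl-4a,5,6,8a-tetrahydronaphthalen-2-yl)oxy]silane F4. F4 is combined with **16** and TiCl4 in CH2Cl2 at −78 °C, and the route is rejoined at **18**.

**Step 11.** Water has to reach C2 from the β face between the two axial methyl groups. Capture may therefore be slow, which would allow opening with the other regio- or stereochemistry, or allylic bromination. The fallback sets C2 by hydride delivery and not by anti opening. It sets out from **20**: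
- Conjugate reduction of both enone double bonds with [(Ph3P)CuH]6 (benzene, wet THF) should give methyl (13R)-8-oxo-17-norlabd-1-en-15-oate F5.
- Ketalisation with (Me3SiOCH2)2 and catalytic Me3SiOTf (CH2Cl2, −78 °C) gives methyl (13R)-8,8-(ethylenedioxy)-17-norlabd-1-en-15-oate F6.
- Hydroboration from the α face with boron at the non-neopentyl C2 (BH3·THF, 0 °C; NaBO3·4H2O) gives methyl (13R)-8,8-(ethylenedioxy)-2α-hydroxy-17-norlabdan-15-oate F7.
- Dess–Martin oxidation gives methyl (13R)-8,8-(ethylenedioxy)-2-oxo-17-norlabdan-15-oate F8.
- LiBH(s-Bu)3 (THF, −78 °C) attacks from the open α face and gives methyl (13R)-8,8-(ethylenedioxy)-2β-hydroxy-17-norlabdan-15-oate F9.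
- Pyridinium p-toluenesulfonate in acetone/H2O removes the ketal, and the route is rejoined at **23**.

**Step 14.** The basic ylide may enolise the hindered, α-branched C8 ketone and not add to it. That would return the ketone and risk C9. The fallback is a two-stage Peterson olefination with a less basic, more nucleophilic reagent. It sets out from **23**: Me3SiCH2MgCl with CeCl3 (THF, −78 °C to 0 °C) should add to the ketone in preference to the ester and give methyl (13R)-2β,8-dihydroxy-17-(trimethylsilyl)labdan-15-oate F10. Aqueous HF in MeCN at 0 °C then eliminates the β-hydroxysilane, and the route is rejoined at **24**.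

## Further compounds

F1 | step 1 | (3R)-3-ethenyl-2,4,4-trimethylcyclohexan-1-one (mixture at C2) | O=C1CCC(C)(C)[C@H](C=C)C1C
F2 | step 1 | [(3S)-3-ethenyl-2,4,4-trimethylcyclohex-1-en-1-yl]oxy(trimethyl)silane | C=C[C@@H]1C(C)=C(O[Si](C)(C)C)CCC1(C)C
F3 | step 3 | (5S,6R)-5-(1,2-dihydroxyethyl)-6-(2,3-dihydroxy-2-methylpropyl)-4,4,6-trimethylcyclohex-1-en-1-yl trifluoromethanesulfonate (carbinol epimers) | FC(F)(F)S(=O)(=O)OC1=CCC(C)(C)[C@H](C(O)CO)[C@@]1(C)CC(C)(O)CO
F4 | step 9 | trimethyl[(5,5,8a-trimethyl-4a,5,6,8a-tetrahydronaphthalen-2-yl)oxy]silane (C5 and C10 as in 12) | C[Si](C)(C)OC1C=C[C@H]2C(C)(C)CC=C[C@]2(C)C=1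
F5 | step 11 | methyl (13R)-8-oxo-17-norlabd-1-en-15-oate | O=C1CC[C@H]2C(C)(C)CC=C[C@]2(C)[C@H]1CC[C@@H](C)CC(=O)OC
F6 | step 11 | methyl (13R)-8,8-(ethylenedioxy)-17-norlabd-1-en-15-oate | O1CCOC12CC[C@H]3C(C)(C)CC=C[C@]3(C)[C@H]2CC[C@@H](C)CC(=O)OC
F7 | step 11 | methyl (13R)-8,8-(ethylenedioxy)-2α-hydroxy-17-norlabdan-15-oate | O1CCOC12CC[C@H]3C(C)(C)C[C@H](O)C[C@]3(C)[C@H]2CC[C@@H](C)CC(=O)OC
F8 | step 11 | methyl (13R)-8,8-(ethylenedioxy)-2-oxo-17-norlabdan-15-oate | O1CCOC12CC[C@H]3C(C)(C)CC(=O)C[C@]3(C)[C@H]2CC[C@@H](C)CC(=O)OC
F9 | step 11 | methyl (13R)-8,8-(ethylenedioxy)-2β-hydroxy-17-norlabdan-15-oate | O1CCOC12CC[C@H]3C(C)(C)C[C@@H](O)C[C@]3(C)[C@H]2CC[C@@H](C)CC(=O)OC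
F10 | step 14 | methyl (13R)-2β,8-dihydroxy-17-(trimethylsilyl)labdan-15-oate (epimers at C8) | C[Si](C)(C)CC1(O)CC[C@H]2C(C)(C)C[C@@H](O)C[C@]2(C)[C@H]1CC[C@@H](C)CC(=O)OC
A1 | alternative 1 | methyl (2E,8E,10E)-5-(tert-butyldimethylsilyloxy)-3,7,7-trimethyl-11-(triethylsilyloxy)undeca-2,8,10-trienoate (single enantiomer at C5 of the chain) | COC(=O)/C=C(\C)C[C@@H](O[Si](C)(C)C(C)(C)C)CC(C)(C)/C=C/C=C/O[Si](CC)(CC)CC
A2 | alternative 1 | trans-octalin with C6=C7 alkene, C9β methyl ester, C8β triethylsilyl ether and C2α tert-butyldimethylsilyl ether | CC[Si](CC)(CC)O[C@H]1C=C[C@H]2C(C)(C)C[C@H](O[Si](C)(C)C(C)(C)C)C[C@]2(C)[C@H]1C(=O)OC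
A3 | alternative 2 | methyl (13R)-2β-[(bromomethyl)dimethylsilyloxy]-8,8-(ethylenedioxy)-17,20-dinorlabd-5(10)-en-15-oate | C12(OCCO1)CCC3=C(C[C@H](O[Si](C)(C)CBr)CC3(C)C)[C@H]2CC[C@@H](C)CC(=O)OC
A4 | alternative 2 | cyclic siloxane (O2–SiMe2–C20 bridge) of methyl 8,8-(ethylenedioxy)-2β-hydroxy-17-norlabdan-15-oate | C12(OCCO1)CC[C@H]3C(C)(C)C[C@@H]4C[C@]3(C[Si](C)(C)O4)[C@H]2CC[C@@H](C)CC(=O)OC
A5 | alternative 3 | (6R)-4,4-dimethyl-6-[(1Z)-2-methyl-3-(2-methyl-1,3-dioxolan-2-yl)prop-1-en-1-yl]oxan-2-one | O=C1CC(C)(C)C[C@@H](O1)/C=C(/C)\CC2(C)OCCO2
A6 | alternative 3 | (1S,2S)-2,6,6-trimethyl-2-[(2-methyl-1,3-dioxolan-2-yl)methyl]cyclohex-3-ene-1-carboxylic acid | OC(=O)[C@H]1C(C)(C)CC=C[C@]1(C)CC2(C)OCCO2
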